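**Retrosynthetic overview**

- The route rests on ring C, a 4-alkyl-2-methoxyphenol (C1' carries the CH2CH2 link to chromone C2, OMe on C3', OH on C4'). It is treated as the dehydrogenated form of a 4-alkyl-2-methoxycyclohex-2-enone whose C4' carbonyl oxygen becomes the phenol oxygen.
- Last disconnection: aromatisation of cyclohexenone 13 by loss of H2 across C5'–C6'.
- Key disconnection: C1'–C6' (Michael addition) and C2'–C3' (aldol condensation), which leads back to chromonyl butanal 6 and 1-methoxybut-3-en-2-one 10.
- Aldehyde 6 comes from acetophenone 1 and methyl hex-5-enoate 2 (Claisen condensation, cyclodehydration, alkene cleavage). Enone 10 comes from methoxyacetyl chloride 7 and vinylmagnesium bromide 9 through the Weinreb amide.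
- Ring order: ring A is bought, the pyranone ring B is closed in step 2, ring C is closed in step 6 and aromatised in step 7.

Key step: step 6

Remark: the target is achiral, so the one stereocentre that appears on the way (C1' in 11 to 14) is carried as the racemate and disappears in step 7. The side chain is brought in as a terminal alkene and not as a free alcohol, so that the acid-mediated chromone closure cannot be diverted to a spiroketal by a pendant hydroxyl.

**Route**

Step 1
Reactants: 1 1-(2-hydroxy-4,5-dimethoxyphenyl)ethanone; 2 methyl hex-5-enoate
Product: 3 1-(2-hydroxy-4,5-dimethoxyphenyl)oct-7-ene-1,3-dione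
Conditions: NaH (4 equiv), THF, reflux; then aq. HCl, 0 °C
Reagents that add atoms: none
Why: Crossed Claisen condensation, in which the phenoxide–enolate dianion of the acetophenone is C-acylated by the unhindered methyl ester and the equilibrium is drained by formation of the stabilised β-diketonate, while the terminal alkene is inert to the base.

Step 2
Reactants: 3 1-(2-hydroxy-4,5-dimethoxyphenyl)oct-7-ene-1,3-dione
Product: 4 6,7-dimethoxy-2-(pent-4-en-1-yl)-4H-chromen-4-one
Conditions: conc. HCl (cat.), MeOH, 60 °C
Reagents that add atoms: none
Why: Acid-catalysed cyclodehydration of an o-hydroxyaryl β-diketone (the closing stage of the Baker–Venkataraman/Kostanecki chromone synthesis), in which the phenol adds to the distal ketone and the hemiketal loses water to the conjugated pyranone; the side chain carries no hydroxyl that could compete.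

Step 3
Reactants: 4 6,7-dimethoxy-2-(pent-4-en-1-yl)-4H-chromen-4-one
Product: 6 4-(6,7-dimethoxy-4-oxo-4H-chromen-2-yl)butanal, via vicinal diol 5 (not isolated)
Conditions: OsO4 (2 mol%), NaIO4 (4 equiv), 2,6-lutidine (2 equiv), dioxane/H2O (3:1), rt
Reagents that add atoms: osmium tetroxide, O=[Os](=O)(=O)=O; sodium periodate, [Na+].[O-]I(=O)(=O)=O (terminal oxygen source that re-forms OsO4)
Why: Lemieux–Johnson oxidative cleavage, in which OsO4 should dihydroxylate the isolated monosubstituted alkene much faster than the electron-poor trisubstituted C2=C3 bond of the chromone and periodate cleaves the diol to the aldehyde, with lutidine suppressing over-oxidation.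

Step 4
Reactants: 7 methoxyacetyl chloride
Product: 8 N,2-dimethoxy-N-methylacetamide
Conditions: MeNHOMe·HCl (1.1 equiv), Et3N (2.3 equiv), CH2Cl2, 0 °C → rt
Reagents that add atoms: N,O-dimethylhydroxylamine hydrochloride, CNOC.Cl
Why: Straightforward N-acylation of the liberated hydroxylamine by the acid chloride to give the Weinreb amide.

Step 5
Reactants: 8 N,2-dimethoxy-N-methylacetamide; 9 vinylmagnesium bromide
Product: 10 1-methoxybut-3-en-2-one
Conditions: THF, −20 → 0 °C; inverse quench into cold 2 M HCl; BHT (trace); distilled at reduced pressure and kept cold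
Reagents that add atoms: none
Why: Weinreb ketone synthesis, in which the magnesium-chelated tetrahedral intermediate prevents a second addition and the acidic inverse quench protonates the released N,O-dimethylhydroxylamine before it can add to the new vinyl ketone.

Step 6
Reactants: 6 4-(6,7-dimethoxy-4-oxo-4H-chromen-2-yl)butanal; 10 1-methoxybut-3-en-2-one
Product: 13 racemic 6,7-dimethoxy-2-[2-(3-methoxy-4-oxocyclohex-2-en-1-yl)ethyl]-4H-chromen-4-one, via Michael adduct 11 (not isolated), via aldol 12 (not isolated)
Conditions: 10 (1.5 equiv, slow addition), pyrrolidine (20 mol%), AcOH (20 mol%), toluene, 0 °C → rt; then 60 °C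
Reagents that add atoms: none
Why: Pyrrolidine condenses with the aldehyde to its enamine, whose β-carbon (the future C1') adds to the terminal carbon of the vinyl ketone (C6'), and hydrolysis returns the 1,5-keto aldehyde 11. The methoxy-bearing α-carbon of the ketone (C3'), as enol or enamine, then attacks the aldehyde carbon or its iminium form (C2') in a 6-(enolendo)-exo-trig closure to aldol 12, and loss of water (or of the amine) gives the conjugated 2-methoxy enone. The closest known reaction type is the amine-catalysed Robinson annulation (Michael addition then aldol condensation) of α-unbranched aldehydes with vinyl ketones to 4-substituted cyclohex-2-enones, and 1-methoxybut-3-en-2-one is an established annulating vinyl ketone. C1' is formed without control and is racemic, and the carbinol and methoxy centres of 12 are removed on dehydration, which is immaterial because step 7 flattens the ring. The required regiochemistry is secured by ring size, since closure through C5' or attack of the aldehyde α-carbon on the ketone would give four-membered rings, so only the C3' pathway operates and it places OMe next to the carbonyl and the chain para to it; a second Michael addition is disfavoured because the α-branched aldehyde 11 forms its enamine slowly. The buffered, catalytic amine at or below 60 °C is not expected to open the 2-alkylchromone, which normally needs excess secondary amine and prolonged heating.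

Step 7
Reactants: 13 racemic 6,7-dimethoxy-2-[2-(3-methoxy-4-oxocyclohex-2-en-1-yl)ethyl]-4H-chromen-4-one
Product: 15 2-[2-(4-hydroxy-3-methoxyphenyl)ethyl]-6,7-dimethoxy-4H-chromen-4-one, via cross-conjugated dienone 14 (not isolated)
Conditions: Pd(OCOCF3)2 (5 mol%), 2-(dimethylamino)pyridine (10 mol%), TsOH·H2O (20 mol%), O2 (1 atm), DMSO, 80 °C
Reagents that add atoms: none
Why: Aerobic palladium-catalysed dehydrogenation of a cyclohexenone to a phenol, in which divalent palladium forms the enolate at C5' (the only sp3 α-carbon), β-hydride elimination from C6' gives the 2,5-cyclohexadienone 14, this tautomerises at once to the phenol by shift of the C1' hydrogen to oxygen, and O2 re-oxidises zerovalent palladium, so the C4' hydroxyl appears free without any protecting group.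

**Compound list**

1 | 1-(2-hydroxy-4,5-dimethoxyphenyl)ethanone | CC(=O)c1cc(OC)c(OC)cc1O | starting material
2 | methyl hex-5-enoate | C=CCCCC(=O)OC | starting material
3 | 1-(2-hydroxy-4,5-dimethoxyphenyl)oct-7-ene-1,3-dione | C=CCCCC(=O)CC(=O)c1cc(OC)c(OC)cc1O | intermediate
4 | 6,7-dimethoxy-2-(pent-4-en-1-yl)-4H-chromen-4-one | C=CCCCc1cc(=O)c2cc(OC)c(OC)cc2o1 | intermediate
5 | 2-(4,5-dihydroxypentyl)-6,7-dimethoxy-4H-chromen-4-one (racemic, not isolated) | OCC(O)CCCc1cc(=O)c2cc(OC)c(OC)cc2o1 | intermediate
6 | 4-(6,7-dimethoxy-4-oxo-4H-chromen-2-yl)butanal | COc1cc2oc(CCCC=O)cc(=O)c2cc1OC | intermediate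
7 | methoxyacetyl chloride | COCC(=O)Cl | starting material
8 | N,2-dimethoxy-N-methylacetamide | COCC(=O)N(C)OC | intermediate
9 | vinylmagnesium bromide | C=C[Mg]Br | starting material
10 | 1-methoxybut-3-en-2-one | C=CC(=O)COC | intermediate
11 | 2-[2-(6,7-dimethoxy-4-oxo-4H-chromen-2-yl)ethyl]-6-methoxy-5-oxohexanal (racemic, not isolated) | COCC(=O)CCC(C=O)CCc1cc(=O)c2cc(OC)c(OC)cc2o1 | intermediate
12 | 2-[2-(2-hydroxy-3-methoxy-4-oxocyclohexyl)ethyl]-6,7-dimethoxy-4H-chromen-4-one (mixture of diastereomers, not isolated) | COC1C(O)C(CCc2cc(=O)c3cc(OC)c(OC)cc3o2)CCC1=O | intermediate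
13 | 6,7-dimethoxy-2-[2-(3-methoxy-4-oxocyclohex-2-en-1-yl)ethyl]-4H-chromen-4-one (racemic) | COC1=CC(CCc2cc(=O)c3cc(OC)c(OC)cc3o2)CCC1=O | intermediate
14 | 6,7-dimethoxy-2-[2-(3-methoxy-4-oxocyclohexa-2,5-dien-1-yl)ethyl]-4H-chromen-4-one (not isolated) | COC1=CC(CCc2cc(=O)c3cc(OC)c(OC)cc3o2)C=CC1=O | intermediate
15 | 2-[2-(4-hydroxy-3-methoxyphenyl)ethyl]-6,7-dimethoxy-4H-chromen-4-one | COc1cc(CCc2cc(=O)c3cc(OC)c(OC)cc3o2)ccc1O | target

**Step count**

Total steps: 7. Longest linear sequence: 5 steps (steps 1, 2, 3, 6, 7); the enone branch (steps 4 and 5) joins at step 6.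

**Steps most likely to fail**

1. Step 6 (key annulation). The vinyl ketone may be consumed by amine-induced polymerisation or by aza-Michael addition of the catalyst. Pyrrolidine may also attack C2 of the chromone and open the pyranone ring, or the sequence may stall at the keto aldehyde and drift into intermolecular aldol oligomerisation.
Fallback, from 6 back to 13, is a stoichiometric Stork enamine annulation in which no free secondary amine is present during C–C bond formation. Aldehyde 6 is condensed with the less nucleophilic morpholine (K2CO3, toluene, rt) to the enamine 6,7-dimethoxy-2-[(3E)-4-(morpholin-4-yl)but-3-en-1-yl]-4H-chromen-4-one F1. With enone 10 in MeCN (0 °C → rt) this should give, by hetero-Diels–Alder addition (a formal Michael addition), the aminal 2-{2-[6-(methoxymethyl)-2-(morpholin-4-yl)-3,4-dihydro-2H-pyran-3-yl]ethyl}-6,7-dimethoxy-4H-chromen-4-one F2. Warming in aqueous AcOH/NaOAc hydrolyses F2 to keto aldehyde 11, which under the same acidic buffer closes through aldol 12 to cyclohexenone 13.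

2. Step 7 (dehydrogenation). The catalyst may aggregate to palladium black before conversion is complete. Oxidation may also occur at the activated CH2 next to chromone C2, or the electron-rich guaiacol product may be oxidised further under O2 at 80 °C.
Fallback, from 13 back to 15, is a Saegusa–Ito sequence at room temperature without oxygen or acid. Enone 13 is converted with TMSOTf/Et3N (CH2Cl2, 0 °C) into the cross-conjugated silyl dienol ether 6,7-dimethoxy-2-{2-[3-methoxy-4-(trimethylsilyloxy)cyclohexa-2,4-dien-1-yl]ethyl}-4H-chromen-4-one F3. Treatment with Pd(OAc)2 (1.1 equiv, MeCN, rt) should give dienone 14, which tautomerises to target 15.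

3. Step 5 (vinyl ketone). The liberated N,O-dimethylhydroxylamine or a second equivalent of Grignard reagent may add in conjugate fashion to the nascent enone. The small, water-miscible, polymerisable product may also be lost on extraction, concentration and distillation.
Fallback, from 9 back to 10, passes through a stable alcohol and generates no amine. Vinylmagnesium bromide 9 is added to methoxyacetaldehyde (THF, −78 °C) to give 1-methoxybut-3-en-2-ol F4, which can be stored and distilled and is also an article of commerce. It is oxidised with activated MnO2 (excess, CH2Cl2, rt) immediately before use, and the filtered solution of 10 is taken directly into step 6.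

**Further compounds**

F1 | step 6 | 6,7-dimethoxy-2-[(3E)-4-(morpholin-4-yl)but-3-en-1-yl]-4H-chromen-4-one | COc1cc2oc(CC/C=C/N3CCOCC3)cc(=O)c2cc1OC
F2 | step 6 | 2-{2-[6-(methoxymethyl)-2-(morpholin-4-yl)-3,4-dihydro-2H-pyran-3-yl]ethyl}-6,7-dimethoxy-4H-chromen-4-one (mixture of diastereomers) | COCC1=CCC(CCc2cc(=O)c3cc(OC)c(OC)cc3o2)C(N2CCOCC2)O1
F3 | step 7 | 6,7-dimethoxy-2-{2-[3-methoxy-4-(trimethylsilyloxy)cyclohexa-2,4-dien-1-yl]ethyl}-4H-chromen-4-one (racemic) | COC1=CC(CCc2cc(=O)c3cc(OC)c(OC)cc3o2)CC=C1O[Si](C)(C)C
F4 | step 5 | 1-methoxybut-3-en-2-ol (racemic) | C=CC(O)COC
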